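**Plan**
- Cuts: the two benzyl ethers go last. The naphthalene is traced back to an oxygen-bridged adduct, which is cut at C2a′–C8b′ and C5′–C5a′ into a tethered aryne and a 3-benzyloxyfuran. Further cuts are C3–O1′ (ketalisation), C3a–C3 with C3–N (aryllithium plus furoate) and furan C3–O (Pd etherification).
- Enabling feature: O1′ and C2a′ are both substituents of the spiro carbon C3. A 3-aryloxy-3-(2-furyl) lactam therefore holds the aryne carbon C8b′ (ortho to O1′) and the furan only two atoms (O1′, C3) apart.
- Forward order: lactam ring (step 4), aryl N,O-ketal (step 8), then the five-membered oxa ring and the second carbocycle together (step 10), aromatisation (step 11), hydrogenolysis (step 12).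
- Stereochemistry: C3 is the only stereocentre. Racemic ketal 18 is resolved on a chiral phase (step 9) and the antipode is racemised by acid and recycled. C3 is not ionised afterwards, and the bridgehead centres of 21 are transient.

Key step: step 10

Remark on locants: lactam C1 (C=O), N2, C3 (spiro), C3a, C4 (OMe); naphthofuran O1′, C2′ (= C3), C2a′ to C8b′.
Remark on descriptors: the target is (S) at C3. Ketal 19 and adduct 21 have the same spatial arrangement but are (R), because a furyl or bridgehead carbon outranks the benzo carbon C3a.
Remark on protecting groups and purchase: both hydroxyls travel as benzyl ethers, which tolerate s-BuLi, fluoride and Fe2(CO)9 and fall together in the last step. Acid chloride 5 and amine 6 are taken as purchased.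
Remark on 21: either bridge epimer may form; one is drawn and both give 22.

**Step 1**
Reactants: 1 3-bromofuran
Product: 3 benzyl 3-bromofuran-2-carboxylate, via 3-bromo-2-furyllithium 2 (not isolated)
Conditions: LDA, THF, −78 °C; cannulated into BnOCOCl (1.5 equiv), THF, −78 °C
Reagents that add atoms: benzyl chloroformate, O=C(Cl)OCc1ccccc1
Why: Directed lithiation: LDA removes the C2 proton flanked by the ring oxygen and bromine (no halogen migration at −78 °C), and inverse addition of the furyllithium to excess chloroformate stops the acyl substitution at the ester.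

**Step 2**
Reactants: 3 benzyl 3-bromofuran-2-carboxylate
Product: 4 benzyl 3-(benzyloxy)furan-2-carboxylate
Conditions: BnOH (1.5 equiv), tBuBrettPhos Pd G3 (2 mol %), Cs2CO3, toluene, 80 °C
Reagents that add atoms: benzyl alcohol, OCc1ccccc1
Why: Pd-catalysed C–O cross-coupling of a primary alcohol (Buchwald–Hartwig etherification): oxidative addition is eased by the ortho ester, the bulky biaryl phosphine favours C–O reductive elimination over β-hydride loss, and ester exchange with benzyl alcohol is degenerate.

**Step 3**
Reactants: 5 3-methoxybenzoyl chloride; 6 2-(benzyloxy)ethan-1-amine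
Product: 7 N-[2-(benzyloxy)ethyl]-3-methoxybenzamide
Conditions: Et3N, CH2Cl2, 0 °C → rt
Reagents that add atoms: none
Why: Schotten–Baumann-type N-acylation of a primary amine by an acid chloride, which is fast and selective.

**Step 4**
Reactants: 7 N-[2-(benzyloxy)ethyl]-3-methoxybenzamide; 4 benzyl 3-(benzyloxy)furan-2-carboxylate
Product: 10 rac-2-[2-(benzyloxy)ethyl]-3-[3-(benzyloxy)furan-2-yl]-3-hydroxy-4-methoxyisoindolin-1-one, via dilithiated benzamide 8 (not isolated), via lithium keto amidate 9 (not isolated)
Conditions: s-BuLi (2.2 equiv), TMEDA, THF, −78 °C; then 4, −78 → 0 °C; aq. NH4Cl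
Reagents that add atoms: none
Why: Directed ortho-metalation: the lithium amidate and the methoxy group together place lithium on the carbon between them, the aryllithium acylates with the ester, and the neighbouring amidate nitrogen closes onto the new ketone, so that the hydroxy lactam forms in one flask with C3 racemic.

**Step 5**
Reactants: 11 orcinol
Product: 12 2-iodo-5-methylbenzene-1,3-diol
Conditions: I2, NaHCO3, H2O–THF, 0 °C → rt
Reagents that add atoms: iodine, II
Why: Electrophilic iodination under the iodine–bicarbonate conditions that substitute resorcinols between the two hydroxyls, a preference reinforced here by the methyl group that flanks the other two positions.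

**Step 6**
Reactants: 12 2-iodo-5-methylbenzene-1,3-diol
Product: 13 2-iodo-5-methyl-1,3-bis(trimethylsilyloxy)benzene
Conditions: HMDS, THF, 70 °C; concentrated
Reagents that add atoms: hexamethyldisilazane, C[Si](C)(C)N[Si](C)(C)C
Why: O-silylation of both phenols by HMDS, driven by loss of ammonia, sets up the silyl migration of the next step.

**Step 7**
Reactants: 13 2-iodo-5-methyl-1,3-bis(trimethylsilyloxy)benzene
Product: 17 3-hydroxy-5-methyl-2-(trimethylsilyl)phenyl trifluoromethanesulfonate, via aryllithium 14 (not isolated), via lithium phenoxide 15 (not isolated), via O-silyl aryl triflate 16 (not isolated)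
Conditions: n-BuLi, THF, −78 °C → rt; Tf2O, −78 °C; then MeOH, cat. citric acid, 0 °C
Reagents that add atoms: trifluoromethanesulfonic anhydride, O=S(=O)(OS(=O)(=O)C(F)(F)F)C(F)(F)F
Why: Iodine–lithium exchange followed by retro-Brook 1,3-O→C silyl migration leaves a single lithium phenoxide, which alone is triflated, so the symmetrical diol is differentiated without statistics, and methanol then frees the other phenol from its labile O-silyl ether (the usual route to o-silylaryl triflates).

**Step 8**
Reactants: 10 rac-hydroxy lactam; 17 3-hydroxy-5-methyl-2-(trimethylsilyl)phenyl trifluoromethanesulfonate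
Product: 18 rac-2-[2-(benzyloxy)ethyl]-3-[3-(benzyloxy)furan-2-yl]-4-methoxy-3-[5-methyl-3-(triflyloxy)-2-(trimethylsilyl)phenoxy]isoindolin-1-one
Conditions: 17 (1.5 equiv), (PhO)2P(O)OH (10 mol %), 4 Å MS, CH2Cl2, 0 °C → rt; Et3N quench
Reagents that add atoms: none
Why: Acid-catalysed N,O-ketalisation through an N-acyliminium ion: the tertiary hydroxy lactam ionises readily because furyl and aryl groups stabilise the cation, the phenol (ring deactivated by triflate, carbon positions hindered) adds through oxygen, and sieves drive the equilibrium by taking up water, C3 staying racemic.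

**Step 9**
Reactants: 18 racemic aryl N,O-ketal
Product: 19 (R)-2-[2-(benzyloxy)ethyl]-3-[3-(benzyloxy)furan-2-yl]-4-methoxy-3-[5-methyl-3-(triflyloxy)-2-(trimethylsilyl)phenoxy]isoindolin-1-one
Conditions: preparative SFC, amylose tris(3,5-dimethylphenylcarbamate) phase, CO2–iPrOH (0.1 % Et3N)
Reagents that add atoms: none
Why: Chromatographic resolution of a racemate on a polysaccharide chiral stationary phase, which here supplies the single stereocentre: the (R) enantiomer is kept (assignment by anomalous-dispersion X-ray analysis, S and Si being present), and the antipode is racemised with the acid of step 8 and recycled.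

**Step 10**
Reactants: 19 (R)-aryl N,O-ketal carrying the o-silylaryl triflate
Product: 21 (3R)-oxygen-bridged cycloadduct of the aryne across furan C2/C5 (drawn as the 2a′R,5′R bridge epimer), via aryne 20 (not isolated)
Conditions: CsF (4 equiv), MeCN (2 mM, slow addition of 19), 25 → 50 °C
Reagents that add atoms: none
Why: Proposed new method: fluoride removes the silyl group, triflate leaves and aryne 20 forms ortho to the ketal oxygen, where its in-plane π bond adds across C2 and C5 of the furan held on C3 in a concerted but asynchronous [4+2] cycloaddition; the closest known reaction type is the intramolecular aryne–furan Diels–Alder reaction through ortho tethers that close six-membered or larger rings, while closure of a five-membered ring through a two-atom O–C tether has not been shown. The five-membered ring (C3, O1′, C8a′, C8b′, C2a′) closes in the 5-exo sense with respect to the aryne π bond, in the plane of the arene, as the tethered furan carbon bonds to C8b′, and the six-membered carbocycle (C2a′ to C5a′ plus C8b′) closes as the [4+2] ring bridged by the furan oxygen. The bridgehead centres C2a′ and C5′ are fixed relative to each other by the bicycle, their sense relative to C3 is left uncontrolled and is irrelevant because both vanish on aromatisation, and C3 keeps its configuration because nothing in the neutral medium ionises the ketal. The step needs intramolecular capture to beat fluoride, acetonitrile and a second molecule, which slow release of the aryne at high dilution and the electron-rich 3-benzyloxyfuran held within bonding distance should secure; regiochemistry is enforced by the tether against the intrinsic polarisation of the 3-oxyaryne. The product ring system is strained at C8b′, but aryne additions are strongly exothermic with early transition states in which the forming bonds are long, so only part of that strain should be felt.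

**Step 11**
Reactants: 21 oxygen-bridged cycloadduct
Product: 22 (S)-2-[2-(benzyloxy)ethyl]-4-methoxyisoindolin-1-one spiro-fused at C3 to C2′ of 3′-(benzyloxy)-7′-methyl-2′H-naphtho[1,8-bc]furan
Conditions: Fe2(CO)9 (2.5 equiv), benzene, 60 °C
Reagents that add atoms: none
Why: Deoxygenative aromatisation of a 1,4-epoxy-1,4-dihydronaphthalene with Fe2(CO)9: iron(0) binds the strained enol ether double bond, inserts into a bridgehead C–O bond and carries the bridge oxygen off as CO2 under neutral conditions that leave the N,O-ketal and C3 untouched, the enol ether oxygen becoming the C3′ benzyl ether.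

**Step 12**
Reactants: 22 (S)-dibenzyl ether
Product: 23 CNP0434366.2
Conditions: H2 (1 atm), 10 % Pd/C, EtOAc–EtOH, rt
Reagents that add atoms: none
Why: Hydrogenolysis of the aryl benzyl ether and the alkyl benzyl ether over Pd/C in a neutral medium, in which the quaternary spiro C–O bond is too hindered to be cleaved and C3 is not ionised.

**Compound list**
1 | 3-bromofuran | Brc1ccoc1 | starting material
2 | 3-bromo-2-furyllithium | [Li]c1occc1Br | intermediate
3 | benzyl 3-bromofuran-2-carboxylate | O=C(OCc1ccccc1)c1occc1Br | intermediate
4 | benzyl 3-(benzyloxy)furan-2-carboxylate | O=C(OCc1ccccc1)c1occc1OCc1ccccc1 | intermediate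
5 | 3-methoxybenzoyl chloride | COc1cccc(C(=O)Cl)c1 | starting material
6 | 2-(benzyloxy)ethan-1-amine | NCCOCc1ccccc1 | starting material
7 | N-[2-(benzyloxy)ethyl]-3-methoxybenzamide | COc1cccc(C(=O)NCCOCc2ccccc2)c1 | intermediate
8 | N,2-dilithio-N-[2-(benzyloxy)ethyl]-3-methoxybenzamide | COc1cccc(C(=O)N([Li])CCOCc2ccccc2)c1[Li] | intermediate
9 | N-lithio 2-[3-(benzyloxy)furan-2-carbonyl]-N-[2-(benzyloxy)ethyl]-3-methoxybenzamide | COc1cccc(C(=O)N([Li])CCOCc2ccccc2)c1C(=O)c1occc1OCc1ccccc1 | intermediate
10 | rac-2-[2-(benzyloxy)ethyl]-3-[3-(benzyloxy)furan-2-yl]-3-hydroxy-4-methoxyisoindolin-1-one | COc1cccc2c1C(O)(c1occc1OCc1ccccc1)N(CCOCc1ccccc1)C2=O | intermediate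
11 | orcinol (5-methylbenzene-1,3-diol) | Cc1cc(O)cc(O)c1 | starting material
12 | 2-iodo-5-methylbenzene-1,3-diol | Cc1cc(O)c(I)c(O)c1 | intermediate
13 | 2-iodo-5-methyl-1,3-bis(trimethylsilyloxy)benzene | Cc1cc(O[Si](C)(C)C)c(I)c(O[Si](C)(C)C)c1 | intermediate
14 | 4-methyl-2,6-bis(trimethylsilyloxy)phenyllithium | Cc1cc(O[Si](C)(C)C)c([Li])c(O[Si](C)(C)C)c1 | intermediate
15 | lithium 5-methyl-2-(trimethylsilyl)-3-(trimethylsilyloxy)phenoxide | Cc1cc(O[Li])c([Si](C)(C)C)c(O[Si](C)(C)C)c1 | intermediate
16 | 5-methyl-2-(trimethylsilyl)-3-(trimethylsilyloxy)phenyl trifluoromethanesulfonate | Cc1cc(OS(=O)(=O)C(F)(F)F)c([Si](C)(C)C)c(O[Si](C)(C)C)c1 | intermediate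
17 | 3-hydroxy-5-methyl-2-(trimethylsilyl)phenyl trifluoromethanesulfonate | Cc1cc(O)c([Si](C)(C)C)c(OS(=O)(=O)C(F)(F)F)c1 | intermediate
18 | rac-2-[2-(benzyloxy)ethyl]-3-[3-(benzyloxy)furan-2-yl]-4-methoxy-3-[5-methyl-3-(triflyloxy)-2-(trimethylsilyl)phenoxy]isoindolin-1-one | COc1cccc2c1C(c1occc1OCc1ccccc1)(Oc1cc(C)cc(OS(=O)(=O)C(F)(F)F)c1[Si](C)(C)C)N(CCOCc1ccccc1)C2=O | intermediate
19 | (R)-enantiomer of 18 | COc1cccc2c1[C@](c1occc1OCc1ccccc1)(Oc1cc(C)cc(OS(=O)(=O)C(F)(F)F)c1[Si](C)(C)C)N(CCOCc1ccccc1)C2=O | intermediate
20 | (R)-aryne: 19 with a C≡C bond between the former C–SiMe3 and C–OTf carbons (3-(5-methyl-2,3-didehydrophenoxy) group) | COc1cccc2c1[C@](c1occc1OCc1ccccc1)(OC1=CC(C)=CC#C1)N(CCOCc1ccccc1)C2=O | intermediate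
21 | (3R)-oxygen-bridged cycloadduct: C2a′ (on C3 and C8b′) and C5′ (H, on C5a′) joined by an oxygen bridge and by the C3′(OBn)=C4′ enol ether; drawn 2a′R,5′R, bridge oxygen on the side of the lactam nitrogen | COc1cccc2c1[C@]1(Oc3cc(C)cc4c3[C@]13O[C@@H]4C=C3OCc3ccccc3)N(CCOCc3ccccc3)C2=O | intermediate
22 | (S)-2-[2-(benzyloxy)ethyl]-4-methoxyisoindolin-1-one spiro-fused at C3 to C2′ of 3′-(benzyloxy)-7′-methyl-2′H-naphtho[1,8-bc]furan | COc1cccc2c1[C@]1(Oc3cc(C)cc4ccc(OCc5ccccc5)c1c34)N(CCOCc1ccccc1)C2=O | intermediate
23 | CNP0434366.2: (S)-2-(2-hydroxyethyl)-4-methoxyisoindolin-1-one spiro-fused at C3 to C2′ of 3′-hydroxy-7′-methyl-2′H-naphtho[1,8-bc]furan | COc1cccc2c1[C@]1(Oc3cc(C)cc4ccc(O)c1c34)N(CCO)C2=O | target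

**Step count**
Total: 12 steps. Longest linear sequence: 8 steps (1 → 3 → 4 → 10 → 18 → 19 → 21 → 22 → 23; the branch from orcinol 11 is equally long).

**Steps most likely to fail**

Step 10 (bears the label). The aryne may be lost to fluoride, acetonitrile or a second molecule before the tethered furan reaches the strained geometry that closes the five-membered ring. The fallback uses known reaction types only; it sets out from 17 and 4 and rejoins at 22. Phenol 17 is protected with MOMCl and iPr2NEt as 3-(methoxymethoxy)-5-methyl-2-(trimethylsilyl)phenyl triflate F1. The aryne released from F1 with CsF in MeCN is intercepted by excess furoate 4 in an intermolecular aryne–furan Diels–Alder reaction to give the bridgehead ester F2. This is the regioisomer with ester and MOM ether on the same side, expected because the unsubstituted furan C5 bonds to the aryne carbon remote from oxygen; the other isomer is separated. Fe2(CO)9 then gives the naphthoate F3. HCl in methanol removes the MOM group and the freed peri phenol lactonises to the naphtholactone F4. The dilithiated benzamide 8 (from 7 as in step 4) adds to this strained lactone, and an acid work-up with catalytic TsOH closes the lactam and the spiro ketal to the racemic dibenzyl ether F5. Resolution on the chiral phase as in step 9 gives 22. In this order the C3–O1′ bond and the stereocentre are made after the naphthalene.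

Step 8. The crowded N-acyliminium ion may not take up the hindered, weakly nucleophilic phenol at oxygen fast enough. Protodesilylation of 17, C-alkylation, closure of the side-chain ether oxygen onto C3 or return to 10 could then dominate. The fallback runs from 10 to 18. SOCl2 and 2,6-lutidine in CH2Cl2 at −20 °C convert 10 into the 3-chloro lactam F6. F6 is used at once with 17 and iPr2NEt, so that the ion pair is captured irreversibly by the phenol under base and without acid.

Step 11. Iron may bind the alkene without extruding the bridge oxygen from this enol-ether-bearing, peri-strained bicycle, or the bridge may open without loss of oxygen. The fallback changes the oxidation level and runs from 21 to 23. Wet oxalic acid on silica hydrolyses the benzyl enol ether to the bridged α-alkoxy ketone F7. SmI2 in THF–MeOH at −78 °C cleaves the C2a′–O bond next to the ketone to give the β-hydroxy ketone F8. F8 loses water and tautomerises on Et3N or silica to the naphthol F9, already free at C3′. The hydrogenolysis of step 12 then removes the remaining benzyl ether to give 23.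

**Further compounds**
F1 | step 10 | 3-(methoxymethoxy)-5-methyl-2-(trimethylsilyl)phenyl trifluoromethanesulfonate | COCOc1cc(C)cc(OS(=O)(=O)C(F)(F)F)c1[Si](C)(C)C
F2 | step 10 | rac-benzyl 2-(benzyloxy)-8-(methoxymethoxy)-6-methyl-1,4-dihydro-1,4-epoxynaphthalene-1-carboxylate | COCOc1cc(C)cc2c1C1(C(=O)OCc3ccccc3)OC2C=C1OCc1ccccc1
F3 | step 10 | benzyl 2-(benzyloxy)-8-(methoxymethoxy)-6-methyl-1-naphthoate | COCOc1cc(C)cc2ccc(OCc3ccccc3)c(C(=O)OCc3ccccc3)c12
F4 | step 10 | 3-(benzyloxy)-7-methyl-2H-naphtho[1,8-bc]furan-2-one | O=C1Oc2cc(C)cc3ccc(OCc4ccccc4)c1c23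
F5 | step 10 | racemic form of 22 | COc1cccc2c1C1(Oc3cc(C)cc4ccc(OCc5ccccc5)c1c34)N(CCOCc1ccccc1)C2=O
F6 | step 8 | rac-2-[2-(benzyloxy)ethyl]-3-[3-(benzyloxy)furan-2-yl]-3-chloro-4-methoxyisoindolin-1-one | COc1cccc2c1C(Cl)(c1occc1OCc1ccccc1)N(CCOCc1ccccc1)C2=O
F7 | step 11 | (3R)-bridged ketone: 21 with C3′=O and C4′H2 in place of the benzyl enol ether, bridge as in 21 | COc1cccc2c1[C@]1(Oc3cc(C)cc4c3[C@]13O[C@@H]4CC3=O)N(CCOCc3ccccc3)C2=O
F8 | step 11 | β-hydroxy ketone: C2a′–H, C3′=O, C4′H2, C5′–OH, spiro centre as in 21, new centres undefined | COc1cccc2c1[C@]1(Oc3cc(C)cc4c3C1C(=O)CC4O)N(CCOCc1ccccc1)C2=O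
F9 | step 11 | (S)-2-[2-(benzyloxy)ethyl]-4-methoxyisoindolin-1-one spiro-fused at C3 to C2′ of 3′-hydroxy-7′-methyl-2′H-naphtho[1,8-bc]furan | COc1cccc2c1[C@]1(Oc3cc(C)cc4ccc(O)c1c34)N(CCOCc1ccccc1)C2=O
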